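**Plan**

- Retrosynthesis: the five O–benzyl bonds of a perbenzylated flavanone are cut first; then, in ring C, the bonds O1–C8a and C4–C4a, which lifts out the two ortho carbons C4a/C8a of ring A and leaves O1–C2–C3–C4(=O) as a β-lactone; last, the aryl–CH2 bond of the side chain (aryllithium plus 2,2-dimethyloxetane).
- Enabling feature: in ring C the ether oxygen O1 and the carbonyl carbon C4 are 1,3-related across C2–C3, which is a masked 4-aryl-oxetan-2-one. The other two ring atoms are adjacent carbons of ring A, so a 2-fluoroaryllithium (C4a nucleophilic, C8a electrophilic, an aryne equivalent) can be inserted into the strained acyl–O bond, turning the four-membered ring into the six-membered ring C in one step.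
- Forward order: ring A fragment (benzylation, lithiation/oxetane opening, O-benzylation, bromination between F and OBn); ring B fragment to the β-lactone (Claisen condensation, asymmetric transfer hydrogenation, hydrolysis, lactonisation); ring expansion joins the fragments and creates ring C; hydrogenolysis ends the route.
- Stereochemistry: C2 (S) is set once, by Noyori transfer hydrogenation of the β-keto ester, and the C2–O1 bond is never broken afterwards. The 6-alkyl (not 8-alkyl) pattern follows from the position of lithium between F and OBn.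

Key step: step 9

Assumption: the stereocentre of the target is read as (2S), and compounds 1, 3 and 8 are taken as commercially available.

**Route**

Step 1
Reactants: 1 5-fluorobenzene-1,3-diol
Product: 2 1,3-bis(benzyloxy)-5-fluorobenzene
Conditions: BnBr (2.2 equiv), K2CO3, DMF, rt to 50 °C
Reagents that add atoms: benzyl bromide BrCc1ccccc1
Why: Williamson etherification of both phenols should be clean, and benzyl is chosen because it coordinates the base in the next lithiation, survives organolithium chemistry at low temperature and leaves by neutral hydrogenolysis at the end.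

Step 2
Reactants: 2 1,3-bis(benzyloxy)-5-fluorobenzene; 3 2,2-dimethyloxetane
Product: 5 4-[2,6-bis(benzyloxy)-4-fluorophenyl]-2-methylbutan-2-ol, via aryllithium 4 (not isolated)
Conditions: n-BuLi (1.1 equiv), THF, −20 to 0 °C; then 3, BF3·OEt2, −78 °C; aq. NH4Cl
Reagents that add atoms: none
Why: Directed ortho-metalation with n-BuLi under coordination control should remove the proton between the two benzyloxy groups, and the aryllithium should open the BF3-activated oxetane at its unhindered CH2 (Lewis-acid-promoted organolithium opening of an oxetane), ring strain driving formation of the aryl–CH2 bond and unveiling the tertiary alcohol.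

Step 3
Reactants: 5 4-[2,6-bis(benzyloxy)-4-fluorophenyl]-2-methylbutan-2-ol
Product: 6 1,3-bis(benzyloxy)-2-[3-(benzyloxy)-3-methylbutyl]-5-fluorobenzene
Conditions: KH, BnBr, n-Bu4NI (cat.), THF, 0 °C to rt
Reagents that add atoms: benzyl bromide BrCc1ccccc1
Why: Williamson benzylation of the tertiary alkoxide removes the only acidic proton, so that no second alkoxide base is present in the key step, and this ether leaves together with the aryl benzyl ethers in the last step.

Step 4
Reactants: 6 1,3-bis(benzyloxy)-2-[3-(benzyloxy)-3-methylbutyl]-5-fluorobenzene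
Product: 7 1,3-bis(benzyloxy)-2-[3-(benzyloxy)-3-methylbutyl]-4-bromo-5-fluorobenzene
Conditions: NBS (1.0 equiv), MeCN, 0 °C, dark
Reagents that add atoms: N-bromosuccinimide O=C1CCC(=O)N1Br
Why: Electrophilic aromatic bromination can only take one of the two equivalent ring positions, each ortho and para to a benzyloxy group and next to fluorine, which places the future carbanion site exactly between F and OBn.

Step 5
Reactants: 8 1-[3,4-bis(benzyloxy)phenyl]ethan-1-one
Product: 9 methyl 3-[3,4-bis(benzyloxy)phenyl]-3-oxopropanoate
Conditions: NaH (2.5 equiv), dimethyl carbonate, THF, reflux; acidic work-up (AcOH)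
Reagents that add atoms: dimethyl carbonate COC(=O)OC
Why: Crossed Claisen condensation of the ketone enolate with the non-enolisable carbonate is driven to completion by deprotonation of the β-keto ester as it forms.

Step 6
Reactants: 9 methyl 3-[3,4-bis(benzyloxy)phenyl]-3-oxopropanoate
Product: 10 methyl (3S)-3-[3,4-bis(benzyloxy)phenyl]-3-hydroxypropanoate
Conditions: RuCl[(S,S)-TsDPEN](p-cymene) (1 mol%), HCO2H/Et3N (5:2), 40 °C
Reagents that add atoms: none
Why: Noyori asymmetric transfer hydrogenation should deliver hydride to the ketone face selected by the (S,S)-diamine ligand, the aryl group lying under the arene ligand in the six-membered transition state, which gives the (S)-carbinol as with acetophenone-type substrates and leaves the benzyl ethers untouched.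

Step 7
Reactants: 10 methyl (3S)-3-[3,4-bis(benzyloxy)phenyl]-3-hydroxypropanoate
Product: 11 (3S)-3-[3,4-bis(benzyloxy)phenyl]-3-hydroxypropanoic acid
Conditions: LiOH·H2O, THF/H2O (3:1), 0 °C; acidic work-up (1 M HCl, 0 °C)
Reagents that add atoms: lithium hydroxide [Li+].[OH-]
Why: Saponification by acyl–oxygen cleavage at 0 °C does not touch the carbinol centre and is mild enough to avoid retro-aldol cleavage or dehydration.

Step 8
Reactants: 11 (3S)-3-[3,4-bis(benzyloxy)phenyl]-3-hydroxypropanoic acid
Product: 13 (4S)-4-[3,4-bis(benzyloxy)phenyl]oxetan-2-one, via mixed carboxylic sulfonic anhydride 12 (not isolated)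
Conditions: PhSO2Cl (2 equiv), pyridine, 0 to 4 °C; cold neutral work-up, used promptly
Reagents that add atoms: none
Why: β-Lactonisation by carboxyl activation (mixed anhydride, then 4-exo-trig attack of the hydroxyl group on the activated carbonyl) closes the ring without breaking the C–O bond of the stereocentre, so the (S) configuration is retained.

Step 9
Reactants: 7 1,3-bis(benzyloxy)-2-[3-(benzyloxy)-3-methylbutyl]-4-bromo-5-fluorobenzene; 13 (4S)-4-[3,4-bis(benzyloxy)phenyl]oxetan-2-one
Product: 16 (2S)-5,7-bis(benzyloxy)-6-[3-(benzyloxy)-3-methylbutyl]-2-[3,4-bis(benzyloxy)phenyl]-2,3-dihydro-4H-chromen-4-one, via aryllithium 14 (not isolated), via lithium aldolate 15 (not isolated)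
Conditions: 7, t-BuLi (2.0 equiv), THF, −78 °C; then 13 (1.05 equiv) in THF, −78 °C; then DMPU, −78 to 0 °C; aq. NH4Cl
Reagents that add atoms: none
Why: Proposed new method: bromine–lithium exchange gives the 2-fluoroaryllithium 14, a 1,2-dipolar aryne equivalent whose carbanion (future C4a) attacks the strained lactone carbonyl of 13 with acyl–oxygen cleavage to release the lithium alkoxide on C2 (15), and this alkoxide, held next to the C–F carbon (future C8a) that the new ortho ketone now activates, displaces fluoride by intramolecular SNAr, so that the two aromatic carbons are inserted into the acyl–O bond and the four-membered ring becomes the six-membered ring C in one flask. The closest known reaction types are the insertion of arynes into the N–C(O) bond of β-lactams to give 2,3-dihydroquinolin-4-ones, the acyl–oxygen opening of β-lactones by organolithium reagents to β-hydroxy ketones, and the SNAr closure of alkoxides onto ortho-fluoroaryl ketones; their union as a two-atom ring expansion of a β-lactone has no direct precedent. Ring C closes by a six-membered addition–elimination at an aromatic sp2 carbon (formally 6-endo-trig toward the ketone-conjugated C8a=C4a bond), with LiF as the thermodynamic sink. No new stereocentre is formed: C2 keeps the (S) configuration of 13 because its C–O bond is never broken, the aryllithium attacking the carbonyl carbon and not the benzylic carbon. The step needs mono-addition and acyl-over-alkyl attack, which the hard aryllithium at −78 °C and the di-ortho-substituted, chelated aldolate should secure; it needs ring closure to outrun retro-aldol cleavage and enolisation, which is favoured because the alkoxide is the only base present and closes intramolecularly at or below 0 °C; and the 6-alkyl pattern of ring A is fixed because lithium sits between F and OBn.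

Step 10
Reactants: 16 (2S)-5,7-bis(benzyloxy)-6-[3-(benzyloxy)-3-methylbutyl]-2-[3,4-bis(benzyloxy)phenyl]-2,3-dihydro-4H-chromen-4-one
Product: 17 (2S)-2-(3,4-dihydroxyphenyl)-5,7-dihydroxy-6-(3-hydroxy-3-methylbutyl)-2,3-dihydro-4H-chromen-4-one
Conditions: H2 (1 atm), 10% Pd/C, EtOAc/MeOH, rt; filtration through Celite, no acid
Reagents that add atoms: none
Why: Catalytic hydrogenolysis cleaves all five benzyl–oxygen bonds under neutral conditions, which should leave the C2 centre, the aryl ketone and the acid-sensitive tertiary alcohol (prone to chroman formation with the neighbouring phenol under acid) intact.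

**Compound list**

1 | 5-fluorobenzene-1,3-diol | Oc1cc(O)cc(F)c1 | starting material
2 | 1,3-bis(benzyloxy)-5-fluorobenzene | Fc1cc(OCc2ccccc2)cc(OCc2ccccc2)c1 | intermediate
3 | 2,2-dimethyloxetane | CC1(C)CCO1 | starting material
4 | [2,6-bis(benzyloxy)-4-fluorophenyl]lithium | [Li]c1c(OCc2ccccc2)cc(F)cc1OCc1ccccc1 | intermediate
5 | 4-[2,6-bis(benzyloxy)-4-fluorophenyl]-2-methylbutan-2-ol | CC(C)(O)CCc1c(OCc2ccccc2)cc(F)cc1OCc1ccccc1 | intermediate
6 | 1,3-bis(benzyloxy)-2-[3-(benzyloxy)-3-methylbutyl]-5-fluorobenzene | CC(C)(OCc1ccccc1)CCc1c(OCc2ccccc2)cc(F)cc1OCc1ccccc1 | intermediate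
7 | 1,3-bis(benzyloxy)-2-[3-(benzyloxy)-3-methylbutyl]-4-bromo-5-fluorobenzene | CC(C)(OCc1ccccc1)CCc1c(OCc2ccccc2)cc(F)c(Br)c1OCc1ccccc1 | intermediate
8 | 1-[3,4-bis(benzyloxy)phenyl]ethan-1-one | CC(=O)c1ccc(OCc2ccccc2)c(OCc2ccccc2)c1 | starting material
9 | methyl 3-[3,4-bis(benzyloxy)phenyl]-3-oxopropanoate | COC(=O)CC(=O)c1ccc(OCc2ccccc2)c(OCc2ccccc2)c1 | intermediate
10 | methyl (3S)-3-[3,4-bis(benzyloxy)phenyl]-3-hydroxypropanoate | COC(=O)C[C@@H](c1ccc(OCc2ccccc2)c(OCc2ccccc2)c1)O | intermediate
11 | (3S)-3-[3,4-bis(benzyloxy)phenyl]-3-hydroxypropanoic acid | OC(=O)C[C@@H](c1ccc(OCc2ccccc2)c(OCc2ccccc2)c1)O | intermediate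
12 | benzenesulfonic (3S)-3-[3,4-bis(benzyloxy)phenyl]-3-hydroxypropanoic anhydride | O=C(C[C@@H](c1ccc(OCc2ccccc2)c(OCc2ccccc2)c1)O)OS(=O)(=O)c1ccccc1 | intermediate
13 | (4S)-4-[3,4-bis(benzyloxy)phenyl]oxetan-2-one | O=C1C[C@@H](c2ccc(OCc3ccccc3)c(OCc3ccccc3)c2)O1 | intermediate
14 | [2,4-bis(benzyloxy)-3-[3-(benzyloxy)-3-methylbutyl]-6-fluorophenyl]lithium | CC(C)(OCc1ccccc1)CCc1c(OCc2ccccc2)cc(F)c([Li])c1OCc1ccccc1 | intermediate
15 | lithium (1S)-1-[3,4-bis(benzyloxy)phenyl]-3-[2,4-bis(benzyloxy)-3-[3-(benzyloxy)-3-methylbutyl]-6-fluorophenyl]-3-oxopropan-1-olate | CC(C)(OCc1ccccc1)CCc1c(OCc2ccccc2)cc(F)c(C(=O)C[C@@H](c2ccc(OCc3ccccc3)c(OCc3ccccc3)c2)O[Li])c1OCc1ccccc1 | intermediate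
16 | (2S)-5,7-bis(benzyloxy)-6-[3-(benzyloxy)-3-methylbutyl]-2-[3,4-bis(benzyloxy)phenyl]-2,3-dihydro-4H-chromen-4-one | CC(C)(OCc1ccccc1)CCc1c(OCc2ccccc2)cc2c(c1OCc1ccccc1)C(=O)C[C@@H](c1ccc(OCc3ccccc3)c(OCc3ccccc3)c1)O2 | intermediate
17 | (2S)-2-(3,4-dihydroxyphenyl)-5,7-dihydroxy-6-(3-hydroxy-3-methylbutyl)-2,3-dihydro-4H-chromen-4-one | CC(C)(O)CCc1c(O)cc2c(c1O)C(=O)C[C@@H](c1ccc(O)c(O)c1)O2 | target

**Step count**

Total step count: 10. Longest linear sequence: 6 steps (steps 1–4, 9, 10; the lactone branch 5–8, 9, 10 is equally long).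

**Steps most likely to fail**

Step 9 (Proposed new method). What may go wrong: a second addition of 14 to the liberated ketone; loss of LiF from 14 (aryne formation) if the exchange mixture warms; and retro-aldol cleavage, enolisation or dehydration of aldolate 15 competing with a slow SNAr closure, which would erode the enantiomeric purity at C2. The fallback sets out from compound 7, comes back at compound 16, and sets C2 last under non-basic conditions. Bromide 7 would be exchanged with t-BuLi as before (aryllithium 14) and acylated with N-methoxy-N-methylacetamide to give the methyl ketone 1-[2,4-bis(benzyloxy)-3-[3-(benzyloxy)-3-methylbutyl]-6-fluorophenyl]ethan-1-one F1. Claisen formylation with ethyl formate and NaH in THF would give the sodium enolate sodium (1Z)-3-[2,4-bis(benzyloxy)-3-[3-(benzyloxy)-3-methylbutyl]-6-fluorophenyl]-3-oxoprop-1-en-1-olate F2. On warming in DMF this enolate should close onto the C–F carbon by SNAr (the closure used for chromones and 4-quinolones from ortho-halogenated aroyl enolates) to the chromone 5,7-bis(benzyloxy)-6-[3-(benzyloxy)-3-methylbutyl]-4H-chromen-4-one F3. Palladium-catalysed asymmetric conjugate addition of 3,4-bis(benzyloxy)phenylboronic acid to F3 would then give 16; the conditions would be Pd(OCOCF3)2, the enantiomer of t-BuPyOX that leads to the 2S product, NH4PF6, H2O, ClCH2CH2Cl, 60 °C.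

Step 2. What may go wrong: metalation next to fluorine instead of between the two ethers (followed by loss of LiF); benzylic deprotonation of a benzyl ether with Wittig rearrangement; or opening of the BF3-activated oxetane at its tertiary carbon. The fallback sets out from compound 1, comes back at compound 5, and replaces both the deprotonation and the oxetane opening. Iodination of 1 between the hydroxyl groups (I2, NaHCO3, H2O, 0 °C, as for resorcinol itself) would give 5-fluoro-2-iodobenzene-1,3-diol F4. Benzylation (BnBr, K2CO3, DMF) would give 1,3-bis(benzyloxy)-5-fluoro-2-iodobenzene F5. Sonogashira coupling with 2-methylbut-3-yn-2-ol (PdCl2(PPh3)2, CuI, Et3N) would give 4-[2,6-bis(benzyloxy)-4-fluorophenyl]-2-methylbut-3-yn-2-ol F6. Diimide reduction of the triple bond (TsNHNH2, NaOAc, DME/H2O, reflux), which spares benzyl ethers and the aryl fluoride, would give compound 5.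

Step 8. What may go wrong: ionisation of the benzylic C–O bond of the electron-rich 4-aryl-β-lactone during formation, purification or storage, leading to decarboxylation to the styrene, oligomerisation or loss of enantiomeric purity. The fallback sets out from compound 10, comes back at compound 15 (and so at 16), and replaces the lactone by an open-chain acyl donor. Ester 10 would be converted with MeNH(OMe)·HCl and i-PrMgCl (THF, −20 °C) into the Weinreb amide (3S)-3-[3,4-bis(benzyloxy)phenyl]-3-hydroxy-N-methoxy-N-methylpropanamide F7. One equivalent of n-BuLi at −78 °C would give its alkoxide, lithium (1S)-1-[3,4-bis(benzyloxy)phenyl]-3-[methoxy(methyl)amino]-3-oxopropan-1-olate F8, which would be added to aryllithium 14 (made from 7 as in step 9). The stable N,O-chelated adduct would give on work-up the β-hydroxy ketone (3S)-3-[3,4-bis(benzyloxy)phenyl]-1-[2,4-bis(benzyloxy)-3-[3-(benzyloxy)-3-methylbutyl]-6-fluorophenyl]-3-hydroxypropan-1-one F9. Deprotonation of F9 with one equivalent of LiN(SiMe3)2 at −78 °C would regenerate aldolate 15, which closes to 16 as in step 9.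

**Further compounds**

F1 | step 9 | 1-[2,4-bis(benzyloxy)-3-[3-(benzyloxy)-3-methylbutyl]-6-fluorophenyl]ethan-1-one | CC(=O)c1c(F)cc(OCc2ccccc2)c(CCC(C)(C)OCc2ccccc2)c1OCc1ccccc1
F2 | step 9 | sodium (1Z)-3-[2,4-bis(benzyloxy)-3-[3-(benzyloxy)-3-methylbutyl]-6-fluorophenyl]-3-oxoprop-1-en-1-olate | [Na+].[O-]/C=C\C(=O)c1c(F)cc(OCc2ccccc2)c(CCC(C)(C)OCc2ccccc2)c1OCc1ccccc1
F3 | step 9 | 5,7-bis(benzyloxy)-6-[3-(benzyloxy)-3-methylbutyl]-4H-chromen-4-one | CC(C)(OCc1ccccc1)CCc1c(OCc2ccccc2)cc2occc(=O)c2c1OCc1ccccc1
F4 | step 2 | 5-fluoro-2-iodobenzene-1,3-diol | Oc1cc(F)cc(O)c1I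
F5 | step 2 | 1,3-bis(benzyloxy)-5-fluoro-2-iodobenzene | Fc1cc(OCc2ccccc2)c(I)c(OCc2ccccc2)c1
F6 | step 2 | 4-[2,6-bis(benzyloxy)-4-fluorophenyl]-2-methylbut-3-yn-2-ol | CC(C)(O)C#Cc1c(OCc2ccccc2)cc(F)cc1OCc1ccccc1
F7 | step 8 | (3S)-3-[3,4-bis(benzyloxy)phenyl]-3-hydroxy-N-methoxy-N-methylpropanamide | CON(C)C(=O)C[C@@H](c1ccc(OCc2ccccc2)c(OCc2ccccc2)c1)O
F8 | step 8 | lithium (1S)-1-[3,4-bis(benzyloxy)phenyl]-3-[methoxy(methyl)amino]-3-oxopropan-1-olate | CON(C)C(=O)C[C@@H](c1ccc(OCc2ccccc2)c(OCc2ccccc2)c1)O[Li]
F9 | step 8 | (3S)-3-[3,4-bis(benzyloxy)phenyl]-1-[2,4-bis(benzyloxy)-3-[3-(benzyloxy)-3-methylbutyl]-6-fluorophenyl]-3-hydroxypropan-1-one | CC(C)(OCc1ccccc1)CCc1c(OCc2ccccc2)cc(F)c(C(=O)C[C@@H](c2ccc(OCc3ccccc3)c(OCc3ccccc3)c2)O)c1OCc1ccccc1
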